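A single pass of the carrier leaves nearly all of the substrate over, because the spent carrier, at 0.30 mM, is charged in the smallest amount.

- midnight: substrate 20 mM; salt in the second phase 50 mM; spent carrier 0.30 mM; the very flask that is asked about, followed so far
- flask: substrate 20 mM; salt in the second phase 50.0 mM; spent carrier 0.30 mM; time 8.0 h; volume of the second phase over the first 1.0

midnight run (percent of the substrate charged)

| time / h | target / % | crystals / % |
|---|---|---|
| 0.200 | 2.7 | 0 |
| 0.333 | 3.4 | 0 |
| 0.500 | 1.8 | 0.4 |
| 0.833 | 2.3 | 1.4 |
| 1.33 | 4.1 | 0 |
| 2.50 | 8.0 | 0 |

(standard deviation of a reading: 1 percentage point)

- for target the crystals are counted in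
- charges count per volume of the first phase; a concentration in a rate is the amount of a species over the volume of its own phase; every rate counts per litre of the first phase
- as a solid, counted per litre of solution: crystals
- the analysis behind the earlier runs scatters by 1 percentage point, standard deviation
- the earlier runs hold the two phases in the same ratio of volumes as the flask asked about

- amount of target and crystals together at 8.0 h, in percent of the substrate charged
- concentration of target in solution at 8.0 h, in percent of saturation

So I wrote the balance of the carrier. Each target made costs one pass, and if y is the fraction of the substrate charged that has become target, the passes per carrier (the turnover number) are y times 66.7. The midnight reading of 8.0 % at 2.50 h, with its scatter of 1 percentage point, gave 2.13 /h: the rounds each carrier made per hour, or turnover frequency.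

The two extremes for the flask at 8.0 h were:

one pass, then stop: y = 1.50 %

rounds at the read pace throughout: y = 25.6 %

That reading already stood at 5.33 rounds, so the carrier was coming back. But the substrate was being used, so I let the pace fall with the fraction left:

y = 22.6 %

The crystals gave me nothing firm, with a highest reading of 1.4 % against that scatter, so I set no saturation of my own.

The forecast said 23 % and 75 %: “I guess near but below saturation”.

The flask gave 23.6 % and 42.9 %, the second 32 points below the forecast.

    spent carrier + salt in the second phase ⇌ fresh carrier + spent salt in the second phase (K = 0.260, k = 210 /M/h)
    substrate + fresh carrier → target + spent carrier (k = 260 /M/h)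
    substrate ⇌ dormant form (K = 0.340, k = 0.240 /h)
    crystals ⇌ target, rate k4*(cs4 - [target]) while solid is left; crystals form when [target] > cs4 (solubility = 11.0 mM, k = 14.0 /h)
    target ⇌ isomer of the product (K = 0.100, k = 0.240 /h)

This flask's 23.6 % of target and 2.27 % of isomer of the product, each made through a pass, are 17.3 rounds per carrier, on average 2.16 /h against the read 2.13 /h. With the charges as made, fresh carrier had a half-life of 0.13 h against the substrate and spent carrier 0.066 h against the salt (forward step alone), while the substrate's half-life by its step was 14 h at 3.20 h. At 8.00 h fresh carrier was made at 0.992 of the rate of its use, each step taken net, and the carrier stood 56.8 % fresh and 43.2 % spent. The flask left until 20 h reached 43.5 % of target and 4.30 % of isomer of the product, which is 31.9 rounds, on average 1.59 /h.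

The earlier runs and the new flask come from a simulation on assumed constants; scatter was added.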